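## Retrosynthetic overview

1. The target comes from its penta-O-benzyl ether by hydrogenolysis. Rings A, B and D are bought as benzene building blocks. Ring C is the only ring made, and it is closed last.
2. Ring C (O1–C2 bond and C3–O bond) comes from phenol-directed epoxidation of an (E)-1,1,3-triarylpropene, followed by 6-endo opening at benzylic C2. C4 controls C3, and C3 controls C2.
3. The C2=C3–ring B unit comes from cross metathesis of a propenyl group with a ring B styrene.
4. The key bond C4–C4a comes from an aromatic Claisen [3,3] rearrangement of a ring A aryl (E)-1-methyl-3-(ring D)allyl ether, with 1,3-chirality transfer from C–O to C–C.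
5. That ether comes from Mitsunobu inversion of a D-lactate ester by the ring A phenol, then reduction and HWE olefination with a ring D benzylphosphonate. Lactate C2 becomes C2, lactate C1 becomes C3, and the phosphonate CH2 becomes C4. The lactate carbon is the only stereocentre bought.

Assumption: the four compounds marked as starting materials in the compound list are catalogue items.

## Route

Step 1
Reactants: 1 2,4-dihydroxy-3-methoxybenzaldehyde
Product: 2 2,4-bis(benzyloxy)-3-methoxybenzaldehyde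
Conditions: BnBr (2.5 equiv), K2CO3, DMF, 60 °C
Reagents that add atoms: benzyl bromide, BrCc1ccccc1
Why: Williamson etherification, in which excess benzyl bromide in warm DMF alkylates both phenols (the chelated 2-OH last), and benzyl is chosen because all benzyl ethers fall in the final hydrogenolysis while the 3-OMe stays.

Step 2
Reactants: 2 2,4-bis(benzyloxy)-3-methoxybenzaldehyde
Product: 3 [2,4-bis(benzyloxy)-3-methoxyphenyl]methanol
Conditions: NaBH4, THF–MeOH, 0 °C
Reagents that add atoms: none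
Why: Borohydride carbonyl reduction, in which the aldehyde is the only reducible group and the benzyl and methyl ethers are inert.

Step 3
Reactants: 3 [2,4-bis(benzyloxy)-3-methoxyphenyl]methanol
Product: 4 diethyl {[2,4-bis(benzyloxy)-3-methoxyphenyl]methyl}phosphonate
Conditions: P(OEt)3 (3 equiv), ZnI2 (1.5 equiv), toluene, reflux
Reagents that add atoms: triethyl phosphite, CCOP(OCC)OCC
Why: ZnI2-mediated Michaelis–Arbuzov-type phosphonylation, in which the Lewis acid activates the electron-rich benzylic alcohol for capture by the phosphite, giving the phosphonate directly and avoiding an unstable benzylic halide.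

Step 4
Reactants: 5 methyl (R)-lactate; 6 3-(benzyloxy)phenol
Product: 7 methyl (S)-2-[3-(benzyloxy)phenoxy]propanoate
Conditions: PPh3, DIAD, THF, 0 °C to rt
Reagents that add atoms: none
Why: Mitsunobu reaction, in which SN2 displacement of the activated lactate hydroxyl by the phenol goes with clean inversion, so the bought (R) centre becomes the (S) aryl ether centre.

Step 5
Reactants: 7 methyl (S)-2-[3-(benzyloxy)phenoxy]propanoate; 4 diethyl {[2,4-bis(benzyloxy)-3-methoxyphenyl]methyl}phosphonate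
Product: 9 1-(benzyloxy)-3-{[(2S,3E)-4-[2,4-bis(benzyloxy)-3-methoxyphenyl]but-3-en-2-yl]oxy}benzene, via (S)-2-[3-(benzyloxy)phenoxy]propanal 8 (not isolated)
Conditions: 7, i-Bu2AlH (1.05 equiv), toluene, −78 °C; then 4 + KN(SiMe3)2 (THF, −78 °C) added, −78 °C to rt; aq potassium sodium tartrate
Reagents that add atoms: none
Why: Partial ester reduction followed in the same flask by Horner–Wadsworth–Emmons olefination, in which the aluminium hemiacetal releases 8 only as it is consumed so the α-aryloxy centre is not epimerised, and the benzylic phosphonate gives the E alkene (>20:1) needed for clean chirality transfer.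

Step 6
Reactants: 9 1-(benzyloxy)-3-{[(2S,3E)-4-[2,4-bis(benzyloxy)-3-methoxyphenyl]but-3-en-2-yl]oxy}benzene
Product: 11 5-(benzyloxy)-2-{(1R,2E)-1-[2,4-bis(benzyloxy)-3-methoxyphenyl]but-2-en-1-yl}phenol, via ortho-dienone 10 (not isolated)
Conditions: PhNEt2 (0.1 M), 175 °C, sealed tube, Ar, 4 h; chromatography removes the minor Z alkene and the minor regioisomer
Reagents that add atoms: none
Why: Aromatic Claisen [3,3]-sigmatropic rearrangement, in which the suprafacial shift through the chair transition state with methyl equatorial carries the (S) C–O centre over into the new C4–C4a bond (R) and an E propenyl group, the bulky allyl terminus prefers the ortho carbon para to OBn over the one flanked by two oxygens, and dienone 10 tautomerises to the phenol that is the future O1.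

Step 7
Reactants: 12 3,4-bis(benzyloxy)benzaldehyde
Product: 13 1,2-bis(benzyloxy)-4-ethenylbenzene
Conditions: MePPh3Br, KOt-Bu, THF, 0 °C to rt
Reagents that add atoms: methyltriphenylphosphonium bromide, C[P+](c1ccccc1)(c1ccccc1)c1ccccc1.[Br-]
Why: Wittig methylenation, in which the non-stabilised ylide turns the aldehyde into the terminal styrene without touching the benzyl ethers.

Step 8
Reactants: 11 5-(benzyloxy)-2-{(1R,2E)-1-[2,4-bis(benzyloxy)-3-methoxyphenyl]but-2-en-1-yl}phenol; 13 1,2-bis(benzyloxy)-4-ethenylbenzene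
Product: 14 5-(benzyloxy)-2-{(1R,2E)-3-[3,4-bis(benzyloxy)phenyl]-1-[2,4-bis(benzyloxy)-3-methoxyphenyl]prop-2-en-1-yl}phenol
Conditions: 13 (3 equiv), second-generation Grubbs catalyst RuCl2(=CHPh)(PCy3)(H2IMes) (5 mol %), 1,4-benzoquinone (10 mol %), CH2Cl2, 40 °C
Reagents that add atoms: none
Why: Olefin cross metathesis, in which the propenyl group exchanges its ethylidene end for the benzylidene of 13 with loss of volatile propene, the conjugated E styrene is the thermodynamic product, C4 is not involved, and benzoquinone suppresses ruthenium hydride isomerisation.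

Step 9
Reactants: 14 5-(benzyloxy)-2-{(1R,2E)-3-[3,4-bis(benzyloxy)phenyl]-1-[2,4-bis(benzyloxy)-3-methoxyphenyl]prop-2-en-1-yl}phenol
Product: 16 (2R,3S,4R)-7-(benzyloxy)-2-[3,4-bis(benzyloxy)phenyl]-4-[2,4-bis(benzyloxy)-3-methoxyphenyl]-3,4-dihydro-2H-chromen-3-ol (2,3-trans-3,4-cis), via trans-epoxide 15 (not isolated)
Conditions: VO(acac)2 (5 mol %), t-BuOOH (1.3 equiv, decane), CH2Cl2, 0 °C to rt; then CF3CO2H (10 mol %), 0 °C
Reagents that add atoms: tert-butyl hydroperoxide, CC(C)(C)OO
Why: Phenol-directed vanadium-catalysed epoxidation followed by acid-triggered 6-endo epoxide opening, in which the peroxide bound to the ring A phenoxide reaches the alkene face on ring A's side in the rotamer that turns bulky ring D away (so O3 ends cis to ring D), and the phenol then attacks the p-benzyloxybenzylic C2 with inversion to give the 2,3-trans ring C.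

Step 10
Reactants: 16 (2R,3S,4R)-7-(benzyloxy)-2-[3,4-bis(benzyloxy)phenyl]-4-[2,4-bis(benzyloxy)-3-methoxyphenyl]-3,4-dihydro-2H-chromen-3-ol
Product: 17 (2R,3S,4S)-2-(3,4-dihydroxyphenyl)-4-(2,4-dihydroxy-3-methoxyphenyl)-3,4-dihydro-2H-chromene-3,7-diol
Conditions: H2 (1 atm), Pd(OH)2/C, THF–MeOH 1:1, rt, work-up under Ar
Reagents that add atoms: none
Why: Catalytic hydrogenolysis, in which the five O-benzyl groups are cleaved at one atmosphere while the methyl ether, the cyclic C2–O1 bond and the three stereocentres stay untouched (the C4 descriptor changes from R to S only through CIP priorities, not in space).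

## Compound list

1 | 2,4-dihydroxy-3-methoxybenzaldehyde | COc1c(O)ccc(C=O)c1O | starting material
2 | 2,4-bis(benzyloxy)-3-methoxybenzaldehyde | COc1c(OCc2ccccc2)ccc(C=O)c1OCc1ccccc1 | intermediate
3 | [2,4-bis(benzyloxy)-3-methoxyphenyl]methanol | COc1c(OCc2ccccc2)ccc(CO)c1OCc1ccccc1 | intermediate
4 | diethyl {[2,4-bis(benzyloxy)-3-methoxyphenyl]methyl}phosphonate | CCOP(=O)(OCC)Cc1ccc(OCc2ccccc2)c(OC)c1OCc1ccccc1 | intermediate
5 | methyl (R)-lactate | C[C@@H](O)C(=O)OC | starting material
6 | 3-(benzyloxy)phenol | Oc1cccc(OCc2ccccc2)c1 | starting material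
7 | methyl (S)-2-[3-(benzyloxy)phenoxy]propanoate | C[C@H](Oc1cccc(OCc2ccccc2)c1)C(=O)OC | intermediate
8 | (S)-2-[3-(benzyloxy)phenoxy]propanal | C[C@H](Oc1cccc(OCc2ccccc2)c1)C=O | intermediate
9 | 1-(benzyloxy)-3-{[(2S,3E)-4-[2,4-bis(benzyloxy)-3-methoxyphenyl]but-3-en-2-yl]oxy}benzene | C[C@H](Oc1cccc(OCc2ccccc2)c1)/C=C/c1ccc(OCc2ccccc2)c(OC)c1OCc1ccccc1 | intermediate
10 | (6S)-3-(benzyloxy)-6-{(1R,2E)-1-[2,4-bis(benzyloxy)-3-methoxyphenyl]but-2-en-1-yl}cyclohexa-2,4-dien-1-one | O=C1C=C(OCc2ccccc2)C=C[C@H]1[C@@H](/C=C/C)c1ccc(OCc2ccccc2)c(OC)c1OCc1ccccc1 | intermediate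
11 | 5-(benzyloxy)-2-{(1R,2E)-1-[2,4-bis(benzyloxy)-3-methoxyphenyl]but-2-en-1-yl}phenol | C/C=C/[C@H](c1ccc(OCc2ccccc2)cc1O)c1ccc(OCc2ccccc2)c(OC)c1OCc1ccccc1 | intermediate
12 | 3,4-bis(benzyloxy)benzaldehyde | O=Cc1ccc(OCc2ccccc2)c(OCc2ccccc2)c1 | starting material
13 | 1,2-bis(benzyloxy)-4-ethenylbenzene | C=Cc1ccc(OCc2ccccc2)c(OCc2ccccc2)c1 | intermediate
14 | 5-(benzyloxy)-2-{(1R,2E)-3-[3,4-bis(benzyloxy)phenyl]-1-[2,4-bis(benzyloxy)-3-methoxyphenyl]prop-2-en-1-yl}phenol | c1ccccc1COc1ccc(/C=C/[C@H](c2ccc(OCc3ccccc3)cc2O)c2ccc(OCc3ccccc3)c(OC)c2OCc2ccccc2)cc1OCc1ccccc1 | intermediate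
15 | (2S,3S)-2-[3,4-bis(benzyloxy)phenyl]-3-{(R)-[4-(benzyloxy)-2-hydroxyphenyl][2,4-bis(benzyloxy)-3-methoxyphenyl]methyl}oxirane | c1ccccc1COc1ccc([C@@H]4O[C@H]4[C@H](c2ccc(OCc3ccccc3)cc2O)c2ccc(OCc3ccccc3)c(OC)c2OCc2ccccc2)cc1OCc1ccccc1 | intermediate
16 | (2R,3S,4R)-7-(benzyloxy)-2-[3,4-bis(benzyloxy)phenyl]-4-[2,4-bis(benzyloxy)-3-methoxyphenyl]-3,4-dihydro-2H-chromen-3-ol | COc1c(OCc2ccccc2)ccc([C@H]2c3ccc(OCc4ccccc4)cc3O[C@H](c3ccc(OCc4ccccc4)c(OCc4ccccc4)c3)[C@H]2O)c1OCc1ccccc1 | intermediate
17 | (2R,3S,4S)-2-(3,4-dihydroxyphenyl)-4-(2,4-dihydroxy-3-methoxyphenyl)-3,4-dihydro-2H-chromene-3,7-diol, 4beta-(2,4-dihydroxy-3-methoxyphenyl)fisetinidol | COc1c(O)ccc([C@H]2c3ccc(O)cc3O[C@H](c3ccc(O)c(O)c3)[C@H]2O)c1O | target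

## Step count and risks

Total steps: 10. Longest linear sequence: 8 (steps 1, 2, 3, 5, 6, 8, 9, 10).

**Step 6 (Claisen rearrangement).**
- Some migration may go to the ortho carbon between the two oxygens.
- Ionisation to the donor-stabilised allyl cation and phenoxide would erode the chirality transfer.
- Thermal elimination to the diene is possible.

The fallback makes the C4–C4a bond by a copper-mediated anti-SN2' allylic arylation, with the same lactate carbon as the stereochemical source. It sets out from 5 and 4. Compound 5 is silylated (TBSCl, imidazole, DMF) to methyl (R)-2-[(tert-butyldimethylsilyl)oxy]propanoate F1. This is reduced with i-Bu2AlH at −78 °C to (R)-2-[(tert-butyldimethylsilyl)oxy]propanal F2. F2 is olefinated in the same flask with the potassium anion of 4 to tert-butyl({(2R,3E)-4-[2,4-bis(benzyloxy)-3-methoxyphenyl]but-3-en-2-yl}oxy)dimethylsilane F3. Treatment with n-Bu4NF frees (2R,3E)-4-[2,4-bis(benzyloxy)-3-methoxyphenyl]but-3-en-2-ol F4. Picolinic acid, DCC and DMAP then give (2R,3E)-4-[2,4-bis(benzyloxy)-3-methoxyphenyl]but-3-en-2-yl pyridine-2-carboxylate F5. [4-(Benzyloxy)-2-(methoxymethoxy)phenyl]magnesium bromide with CuBr·SMe2 in THF at −40 °C displaces the picolinate on the face opposite to it. The product is 4-(benzyloxy)-1-{(1R,2E)-1-[2,4-bis(benzyloxy)-3-methoxyphenyl]but-2-en-1-yl}-2-(methoxymethoxy)benzene F6. The ring A position is fixed here by the bromide from which the Grignard reagent is made. HCl in MeOH removes the MOM group, and the route is rejoined at 11.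

**Step 9 (directed epoxidation and cyclisation).**
- The 3,4-cis outcome rests on acyclic face control of an E alkene, so the all-trans diastereomer may form beside 16.
- 5-exo closure is a possible side path.
- Rearrangement of 15 to a ketone is a possible side path.

The fallback replaces directed oxygen delivery by sterically controlled osmylation followed by a separate cyclodehydration. It sets out from 14. OsO4 (cat.) and N-methylmorpholine N-oxide in acetone–water add from the face away from ring D. This gives (1S,2S,3R)-1-[3,4-bis(benzyloxy)phenyl]-3-[4-(benzyloxy)-2-hydroxyphenyl]-3-[2,4-bis(benzyloxy)-3-methoxyphenyl]propane-1,2-diol F8, which can be purified as a single diastereomer. Pyridinium p-toluenesulfonate in 1,2-dichloroethane at 60 °C ionises only the p-benzyloxybenzylic hydroxyl. The ring A phenol then closes to the 2,3-trans product, and the route is rejoined at 16.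

**Step 8 (cross metathesis).**
- The alkene sits next to a hindered diarylmethine carbon.
- The electron-rich styrene can divert to the stilbene.
- Ruthenium hydrides could move the double bond into conjugation and destroy C4.

The fallback splits the exchange into metathesis with a small partner followed by a cross-coupling. It sets out from 11. Vinylboronic acid pinacol ester with the same ruthenium catalyst gives 5-(benzyloxy)-2-{(1R,2E)-1-[2,4-bis(benzyloxy)-3-methoxyphenyl]-3-(4,4,5,5-tetramethyl-1,3,2-dioxaborolan-2-yl)prop-2-en-1-yl}phenol F7. Suzuki–Miyaura coupling with 4-bromo-1,2-bis(benzyloxy)benzene (Pd(PPh3)4, K2CO3, dioxane–water, 80 °C) retains the alkene geometry, and the route is rejoined at 14.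

## Further compounds

F1 | step 6 | methyl (R)-2-[(tert-butyldimethylsilyl)oxy]propanoate | C[C@@H](O[Si](C)(C)C(C)(C)C)C(=O)OC
F2 | step 6 | (R)-2-[(tert-butyldimethylsilyl)oxy]propanal | C[C@@H](O[Si](C)(C)C(C)(C)C)C=O
F3 | step 6 | tert-butyl({(2R,3E)-4-[2,4-bis(benzyloxy)-3-methoxyphenyl]but-3-en-2-yl}oxy)dimethylsilane | C[C@@H](O[Si](C)(C)C(C)(C)C)/C=C/c1ccc(OCc2ccccc2)c(OC)c1OCc1ccccc1
F4 | step 6 | (2R,3E)-4-[2,4-bis(benzyloxy)-3-methoxyphenyl]but-3-en-2-ol | C[C@@H](O)/C=C/c1ccc(OCc2ccccc2)c(OC)c1OCc1ccccc1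
F5 | step 6 | (2R,3E)-4-[2,4-bis(benzyloxy)-3-methoxyphenyl]but-3-en-2-yl pyridine-2-carboxylate | C[C@@H](OC(=O)c1ccccn1)/C=C/c1ccc(OCc2ccccc2)c(OC)c1OCc1ccccc1
F6 | step 6 | 4-(benzyloxy)-1-{(1R,2E)-1-[2,4-bis(benzyloxy)-3-methoxyphenyl]but-2-en-1-yl}-2-(methoxymethoxy)benzene | C/C=C/[C@H](c1ccc(OCc2ccccc2)cc1OCOC)c1ccc(OCc2ccccc2)c(OC)c1OCc1ccccc1
F7 | step 8 | 5-(benzyloxy)-2-{(1R,2E)-1-[2,4-bis(benzyloxy)-3-methoxyphenyl]-3-(4,4,5,5-tetramethyl-1,3,2-dioxaborolan-2-yl)prop-2-en-1-yl}phenol | CC1(C)OB(/C=C/[C@H](c2ccc(OCc3ccccc3)cc2O)c2ccc(OCc3ccccc3)c(OC)c2OCc2ccccc2)OC1(C)C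
F8 | step 9 | (1S,2S,3R)-1-[3,4-bis(benzyloxy)phenyl]-3-[4-(benzyloxy)-2-hydroxyphenyl]-3-[2,4-bis(benzyloxy)-3-methoxyphenyl]propane-1,2-diol | c1ccccc1COc1ccc([C@H](O)[C@@H](O)[C@H](c2ccc(OCc3ccccc3)cc2O)c2ccc(OCc3ccccc3)c(OC)c2OCc2ccccc2)cc1OCc1ccccc1
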